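**Retrosynthetic overview**
1. Target (2R,3R,4S; aryl/isopropyl trans, isopropyl/isobutyl cis) ⇐ its 5,7-di-O-methyl ether by BBr3. The two methyl ethers leave only the phenol para to the formyl group free, so only that oxygen can become the pyran oxygen.
2. C2–aryl bond, C2 and C3 ⇐ new stereoconvergent, acid-mediated hydroarylation of a (4S)-4H-chromene (made from the lactol in the same pot) with diformylphloroglucinol.
3. Lactol (pyran ring, C4) ⇐ aminocatalytic enantioselective Michael addition/hemiacetalisation of isovaleraldehyde to an o-quinone methide.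
4. o-Quinone methide ⇐ benzylic sulfone ⇐ 4-hydroxy-2,6-dimethoxybenzaldehyde + isovaleraldehyde + sulfinate.
5. Ring order: both benzene rings are bought; the pyran ring is closed in the organocatalytic step and keeps its C4 centre to the end.

Assumption: 4-hydroxy-2,6-dimethoxybenzaldehyde and 2,4,6-trihydroxybenzene-1,3-dicarbaldehyde (diformylphloroglucinol) are bought as catalogue compounds.

**Step 1**
Reactants: 1 4-hydroxy-2,6-dimethoxybenzaldehyde; 2 3-methylbutanal (isovaleraldehyde)
Product: 3 rac-4-hydroxy-2,6-dimethoxy-3-[3-methyl-1-(4-methylbenzenesulfonyl)butyl]benzaldehyde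
Conditions: 2 (1.2 equiv), TolSO2Na (1.5 equiv), HCO2H/H2O 1:1, 40 °C
Reagents that add atoms: sodium p-toluenesulfinate, [Na+].[O-]S(=O)c1ccc(C)cc1
Why: Three-component sulfonyl-Mannich-type Friedel–Crafts reaction: the acid condenses 2 at C3 of 1 (ortho to the free OH, activated by OH and both OMe; C3 and C5 are equivalent) and the soft sulfinate traps the benzylic cation/o-quinone methide before a second arene can; the new centre is racemic and is erased in step 2.

**Step 2**
Reactants: 3 rac-4-hydroxy-2,6-dimethoxy-3-[3-methyl-1-(4-methylbenzenesulfonyl)butyl]benzaldehyde; 2 3-methylbutanal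
Product: 6 (3S,4S)-2-hydroxy-4-isobutyl-3-isopropyl-5,7-dimethoxychromane-6-carbaldehyde (anomer mixture at C2), via o-quinone methide 4 (not isolated), via open-chain aldehyde 5 (not isolated)
Conditions: 2 (3 equiv), (R)-α,α-diphenylprolinol TMS ether (20 mol %), NaHCO3 (1.5 equiv), CH2Cl2/H2O 10:1, 0 °C → rt
Reagents that add atoms: none
Why: Aminocatalytic Michael addition/hemiacetalisation (formal [4+2]) of an aldehyde to an o-quinone methide generated in situ from a 2-(1-sulfonylalkyl)phenol: bicarbonate expels sulfinate from 3 to give 4, the (E)-enamine of 2 and the (R)-catalyst, shielded on one face by the CPh2OTMS group, adds to the methide carbon through the usual synclinal arrangement (enamine nitrogen over the C=O, isobutyl anti to C=O) to set C4 as S (and C3 as S, trans), and the phenol closes on the aldehyde of 5; only C4 is carried on, C3 is re-set in step 3.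

**Step 3**
Reactants: 6 (3S,4S)-2-hydroxy-4-isobutyl-3-isopropyl-5,7-dimethoxychromane-6-carbaldehyde; 7 2,4,6-trihydroxybenzene-1,3-dicarbaldehyde (diformylphloroglucinol)
Product: 9 (2R,3R,4S)-2-(3,5-diformyl-2,4,6-trihydroxyphenyl)-4-isobutyl-3-isopropyl-5,7-dimethoxychromane-6-carbaldehyde, via 4H-chromene 8 (not isolated)
Conditions: TsOH·H2O (10 mol %), 4 Å MS, PhMe, 80 °C; then 7 (1.5 equiv), HFIP/MeCN, 0 °C → rt
Reagents that add atoms: none
Why: Proposed new method: stereoconvergent Brønsted-acid hydroarylation of a 4H-chromene by a diformylated phloroglucinol – the acid first dehydrates lactol 6 to enol ether 8 (erasing C3), re-protonation at C3 occurs anti to the C4 isobutyl group (held pseudoaxial by A1,2 strain and the peri 5-OMe) to give the 3,4-cis oxocarbenium ion, and the one free ring carbon of 7 (O-adducts revert, O→C) attacks C2 anti to the axial isobutyl and trans to isopropyl, the only open face (the 3-epi cation is blocked on both faces and returns to 8), so C3 (R) and C2 (R) both follow from C4; closest known reaction types are acid-catalysed hydroarylation of cyclic enol ethers, aryl C-glycosylation of acylphloroglucinols and the Knoevenagel-type C-alkylation of 7 by aldehydes.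

**Step 4**
Reactants: 9 (2R,3R,4S)-2-(3,5-diformyl-2,4,6-trihydroxyphenyl)-4-isobutyl-3-isopropyl-5,7-dimethoxychromane-6-carbaldehyde
Product: 10 (2R,3R,4S)-2-(3,5-diformyl-2,4,6-trihydroxyphenyl)-5,7-dihydroxy-4-isobutyl-3-isopropylchromane-6-carbaldehyde (target)
Conditions: BBr3 (8 equiv), CH2Cl2, −78 → 0 °C; aq. work-up
Reagents that add atoms: none
Why: Boron tribromide aryl methyl ether cleavage: both OMe groups sit ortho to the formyl group and are cleaved with chelation assistance, the phenols and aldehydes of the other ring are only tied up as borates until work-up, and the C2–O bond should not ionise at low temperature because the C2 aryl ring is deactivated by two formyl groups, so no stereocentre is touched.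

**Compound list**
1 | 4-hydroxy-2,6-dimethoxybenzaldehyde | COc1cc(O)cc(OC)c1C=O | starting material
2 | 3-methylbutanal (isovaleraldehyde) | CC(C)CC=O | starting material
3 | rac-4-hydroxy-2,6-dimethoxy-3-[3-methyl-1-(4-methylbenzenesulfonyl)butyl]benzaldehyde | CC(C)CC(c1c(O)cc(OC)c(C=O)c1OC)S(=O)(=O)c1ccc(C)cc1 | intermediate
4 | o-quinone methide, (E)-2,6-dimethoxy-3-(3-methylbutylidene)-4-oxocyclohexa-1,5-diene-1-carbaldehyde | CC(C)C/C=C1/C(=O)C=C(OC)C(C=O)=C1OC | intermediate
5 | open-chain aldehyde, (2S,3S)-3-(3-formyl-6-hydroxy-2,4-dimethoxyphenyl)-2-isopropyl-5-methylhexanal | CC(C)C[C@H](c1c(O)cc(OC)c(C=O)c1OC)[C@@H](C=O)C(C)C | intermediate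
6 | (3S,4S)-2-hydroxy-4-isobutyl-3-isopropyl-5,7-dimethoxychromane-6-carbaldehyde (C2 anomers) | CC(C)C[C@@H]1c2c(cc(OC)c(C=O)c2OC)OC(O)[C@H]1C(C)C | intermediate
7 | 2,4,6-trihydroxybenzene-1,3-dicarbaldehyde (diformylphloroglucinol) | O=Cc1c(O)cc(O)c(C=O)c1O | starting material
8 | (4S)-4-isobutyl-3-isopropyl-5,7-dimethoxy-4H-chromene-6-carbaldehyde | CC(C)C[C@@H]1c2c(cc(OC)c(C=O)c2OC)OC=C1C(C)C | intermediate
9 | (2R,3R,4S)-2-(3,5-diformyl-2,4,6-trihydroxyphenyl)-4-isobutyl-3-isopropyl-5,7-dimethoxychromane-6-carbaldehyde | CC(C)C[C@@H]1c2c(cc(OC)c(C=O)c2OC)O[C@@H](c2c(O)c(C=O)c(O)c(C=O)c2O)[C@@H]1C(C)C | intermediate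
10 | (2R,3R,4S)-2-(3,5-diformyl-2,4,6-trihydroxyphenyl)-5,7-dihydroxy-4-isobutyl-3-isopropylchromane-6-carbaldehyde | CC(C)C[C@@H]1c2c(cc(O)c(C=O)c2O)O[C@@H](c2c(O)c(C=O)c(O)c(C=O)c2O)[C@@H]1C(C)C | target

**Totals**
Total step count: 4. Longest linear sequence: 4 (1 → 3 → 6 → 9 → 10).

**Three steps most likely to fail**

1. Step 3 (the proposed new step). Compound 7 is a weak, hindered C-nucleophile, enol ether 8 may oligomerise, and the facial selectivity of C3 protonation is untested. The fallback uses known chemistry, sets out from 6 and comes back at 9. Lactol 6 is dehydrated (TsOH cat., toluene, 80 °C, sieves) and 8 is isolated. Acid-catalysed hydroarylation of 8 with phloroglucinol (benzene-1,3,5-triol, 3 equiv, cat. TsOH, dioxane/CH2Cl2, 0 °C), a far stronger nucleophile, gives (2R,3R,4S)-4-isobutyl-3-isopropyl-5,7-dimethoxy-2-(2,4,6-trihydroxyphenyl)chromane-6-carbaldehyde F1, with the same protonation and attack anti to the isobutyl group. Vilsmeier–Haack diformylation (POCl3/DMF 2.5 equiv, MeCN, 0 °C → rt, then aq. NaOAc) of the free trihydroxyphenyl ring gives 9; the methylated, formyl-deactivated ring is not attacked.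

2. Step 2. The alkyl o-quinone methide 4 may tautomerise to the alkenylphenol under base. The sense and level of induction at a methide carbon flanked by an OMe group are also not secured by precedent; only the C4 configuration matters, because C3 is erased in step 3. The fallback replaces enamine/base catalysis by chiral Brønsted acid catalysis; it sets out from 3 and comes back at 8. Sulfone 3 is hydrated through the quinone methide (NaHCO3, THF/H2O, rt) to rac-4-hydroxy-3-(1-hydroxy-3-methylbutyl)-2,6-dimethoxybenzaldehyde F2. Aldehyde 2 is condensed with benzyl carbamate (TsOH cat., toluene, Dean–Stark) to benzyl (E)-(3-methylbut-1-en-1-yl)carbamate F3. F2 and F3 are joined in a chiral phosphoric acid-catalysed [4+2] cycloaddition (TRIP, 5 mol %, toluene, 4 Å MS, 0 °C; the enantiomer of the acid that gives 4S is kept). This gives benzyl [(4S)-6-formyl-4-isobutyl-3-isopropyl-5,7-dimethoxychroman-2-yl]carbamate F4 (C2 and C3 not defined, both erased next). Under the acid of step 3, F4 loses benzyl carbamate to give 8.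

3. Step 1. Phenol 1 is deactivated by its para-formyl group, and diarylmethane formation can compete. The fallback replaces the acid-mediated Friedel–Crafts by a boron-templated ortho-hydroxyalkylation; it sets out from 1 and comes back at 3. Compounds 1 and 2 are heated with phenylboronic acid (EtCO2H cat., toluene, Dean–Stark) to give rac-4-isobutyl-5,7-dimethoxy-2-phenyl-4H-1,3,2-benzodioxaborinine-6-carbaldehyde F5, in which the C–C bond is formed inside the aryl borate. Treatment of F5 with TolSO2Na in HCO2H/H2O opens the boronate and substitutes the benzylic oxygen to give 3.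

**Further compounds**
F1 | step 3 | (2R,3R,4S)-4-isobutyl-3-isopropyl-5,7-dimethoxy-2-(2,4,6-trihydroxyphenyl)chromane-6-carbaldehyde | CC(C)C[C@@H]1c2c(cc(OC)c(C=O)c2OC)O[C@@H](c2c(O)cc(O)cc2O)[C@@H]1C(C)C
F2 | step 2 | rac-4-hydroxy-3-(1-hydroxy-3-methylbutyl)-2,6-dimethoxybenzaldehyde | CC(C)CC(O)c1c(O)cc(OC)c(C=O)c1OC
F3 | step 2 | benzyl (E)-(3-methylbut-1-en-1-yl)carbamate | CC(C)/C=C/NC(=O)OCc1ccccc1
F4 | step 2 | benzyl [(4S)-6-formyl-4-isobutyl-3-isopropyl-5,7-dimethoxychroman-2-yl]carbamate | CC(C)C[C@@H]1c2c(cc(OC)c(C=O)c2OC)OC(NC(=O)OCc2ccccc2)C1C(C)C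
F5 | step 1 | rac-4-isobutyl-5,7-dimethoxy-2-phenyl-4H-1,3,2-benzodioxaborinine-6-carbaldehyde | CC(C)CC1OB(c2ccccc2)Oc2cc(OC)c(C=O)c(OC)c12
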